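**Plan**

1. Retrosynthesis: the three ester C–O bonds at O3, O4 and O5 are cut first, then the ring bond C2–C3 (alkenyl iodide plus aldehyde), then C1=C2 (iodoform carbon on a malonate) and C6–C1 (malonate alkylation). This leaves a four-carbon C3–C6 threitol unit.
2. Enabling feature (shikimate numbering: C1 bears CO2Me, C1=C2, O3–O5 on C3–C5, C6 is CH2): C3 is an allylic carbinol carbon bonded to the vinylic carbon C2 of the enoate in the cyclohexene ring. C2–C3 is therefore the bond an alkenylmetal at C2 makes with an aldehyde at C3, and the trans O4/O5 pair on C4–C5 is the threo diol of D-tartaric acid.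
3. Forward: C3–C6 comes from 2,3-O-isopropylidene-D-threitol; C1 is joined to C6 by malonate alkylation; C2 is added with iodoform and the (E)-β-iodoacrylate is released by decarboxylative elimination. The only ring, the cyclohexene, closes in the nickel/chromium step, and the three esters follow.
4. Stereochemistry: C4 and C5 are bought (D-tartaric acid series). C3 is set in the ring closure under control of the acetal-locked C4, with an inversion route in reserve. The iodoalkene geometry comes from the elimination, and the acyl stereocentres are bought as (R)-2-methylbutanoic acid.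

Key step: step 8

Remark: shikimate numbering is used for chain and ring atoms throughout. The target is read as methyl 3-O-acetyl-4,5-bis-O-[(R)-2-methylbutanoyl]shikimate with the natural (3R,4S,5R) ring configuration. 2,3-O-Isopropylidene-D-threitol (the reduced acetonide of D-tartrate) and (R)-2-methylbutanoic acid are taken as purchasable. In step 11 the less hindered O5 is assumed to be acylated first.

**Route**

Step 1
Reactants: 1 (4R,5R)-2,2-dimethyl-1,3-dioxolane-4,5-dimethanol (2,3-O-isopropylidene-D-threitol)
Product: 2 {(4R,5R)-5-[(4-methoxybenzyloxy)methyl]-2,2-dimethyl-1,3-dioxolan-4-yl}methanol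
Conditions: NaH (1 equiv), 4-methoxybenzyl chloride (1 equiv), Bu4NI (cat.), THF/DMF, 0 °C → rt
Reagents that add atoms: 4-methoxybenzyl chloride, COc1ccc(CCl)cc1
Why: Williamson etherification of the mono-alkoxide; the two hydroxyls of C2-symmetric 1 are equivalent, so monoalkylation gives a single compound, and one equivalent of base limits bis-ether formation.

Step 2
Reactants: 2 {(4R,5R)-5-[(4-methoxybenzyloxy)methyl]-2,2-dimethyl-1,3-dioxolan-4-yl}methanol; 3 diethyl malonate
Product: 5 diethyl 2-({(4R,5R)-5-[(4-methoxybenzyloxy)methyl]-2,2-dimethyl-1,3-dioxolan-4-yl}methyl)malonate, via primary triflate 4 (not isolated)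
Conditions: Tf2O, pyridine, CH2Cl2, −20 °C; then 3 (2.5 equiv), NaH (2.2 equiv), THF/DMF, 0 °C → rt
Reagents that add atoms: diethyl malonate, CCOC(=O)CC(=O)OCC
Why: Sulfonylation followed by SN2 displacement of the primary triflate by the malonate anion (malonic ester alkylation) forms C6–C1; the trans-dioxolane keeps the benzylic ether oxygen from cyclising onto C6, and the excess of 3 limits double alkylation.

Step 3
Reactants: 5 diethyl 2-({(4R,5R)-5-[(4-methoxybenzyloxy)methyl]-2,2-dimethyl-1,3-dioxolan-4-yl}methyl)malonate; 6 iodoform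
Product: 7 diethyl 2-(diiodomethyl)-2-({(4R,5R)-5-[(4-methoxybenzyloxy)methyl]-2,2-dimethyl-1,3-dioxolan-4-yl}methyl)malonate
Conditions: NaH, THF, rt → reflux; then CHI3, reflux
Reagents that add atoms: iodoform, IC(I)I
Why: C-diiodomethylation of an alkylmalonate enolate with iodoform (capture of the diiodocarbene released from CHI3 by base), the established first half of the malonate route to 3-iodo-2-alkylacrylic acids; acetal and benzylic ether are inert to NaH.

Step 4
Reactants: 7 diethyl 2-(diiodomethyl)-2-({(4R,5R)-5-[(4-methoxybenzyloxy)methyl]-2,2-dimethyl-1,3-dioxolan-4-yl}methyl)malonate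
Product: 9 (E)-3-iodo-2-({(4R,5R)-5-[(4-methoxybenzyloxy)methyl]-2,2-dimethyl-1,3-dioxolan-4-yl}methyl)prop-2-enoic acid, via dipotassium malonate 8 (not isolated)
Conditions: KOH, EtOH/H2O (3:1), reflux; then aq. KHSO4 to pH 4, 0 °C
Reagents that add atoms: potassium hydroxide, [K+].[OH-]
Why: Saponification followed by decarboxylative Grob-type elimination of iodide from the malonate dianion, which with alkylmalonates should give the E acid (iodine trans to the carboxyl and thus cis to C6) through the rotamer that keeps the remaining iodine away from the second carboxylate; acetal and benzylic ether withstand hot base and the brief mild acidification.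

Step 5
Reactants: 9 (E)-3-iodo-2-({(4R,5R)-5-[(4-methoxybenzyloxy)methyl]-2,2-dimethyl-1,3-dioxolan-4-yl}methyl)prop-2-enoic acid
Product: 10 methyl (E)-3-iodo-2-({(4R,5R)-5-[(4-methoxybenzyloxy)methyl]-2,2-dimethyl-1,3-dioxolan-4-yl}methyl)prop-2-enoate
Conditions: MeI, K2CO3, DMF, rt
Reagents that add atoms: iodomethane, CI
Why: SN2 O-alkylation of the carboxylate with iodomethane, which avoids acid and leaves the iodoalkene geometry untouched.

Step 6
Reactants: 10 methyl (E)-3-iodo-2-({(4R,5R)-5-[(4-methoxybenzyloxy)methyl]-2,2-dimethyl-1,3-dioxolan-4-yl}methyl)prop-2-enoate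
Product: 11 methyl (E)-2-{[(4R,5R)-5-(hydroxymethyl)-2,2-dimethyl-1,3-dioxolan-4-yl]methyl}-3-iodoprop-2-enoate
Conditions: DDQ, CH2Cl2/aq. NaH2PO4–Na2HPO4 buffer (pH 7), 0 °C → rt
Reagents that add atoms: none
Why: Oxidative cleavage of the electron-rich 4-methoxybenzyl ether by DDQ (hydride abstraction, then hydrolysis of the oxocarbenium ion), to which the iodoalkene, the enoate and the buffered acetal are inert.

Step 7
Reactants: 11 methyl (E)-2-{[(4R,5R)-5-(hydroxymethyl)-2,2-dimethyl-1,3-dioxolan-4-yl]methyl}-3-iodoprop-2-enoate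
Product: 12 methyl (E)-2-{[(4R,5S)-5-formyl-2,2-dimethyl-1,3-dioxolan-4-yl]methyl}-3-iodoprop-2-enoate
Conditions: Dess–Martin periodinane, pyridine, CH2Cl2, 0 °C → rt; used crude
Reagents that add atoms: none
Why: Dess–Martin oxidation of the primary alcohol under non-basic conditions; the α-alkoxy aldehyde should not epimerise, and the trans-disubstituted dioxolane is in any case the more stable arrangement.

Step 8
Reactants: 12 methyl (E)-2-{[(4R,5S)-5-formyl-2,2-dimethyl-1,3-dioxolan-4-yl]methyl}-3-iodoprop-2-enoate
Product: 14 methyl 4,5-O-isopropylideneshikimate (methyl shikimate with O4 and O5 bridged by a trans-fused acetonide; 3-OH free), via alkenylchromium dichloride 13 (not isolated)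
Conditions: CrCl2 (6 equiv), NiCl2 (2 mol %), degassed DMF, 0.005 M, rt; aq. NH4Cl work-up
Reagents that add atoms: none
Why: NiCl2 is reduced by CrCl2 to zerovalent nickel, which inserts into the C2–I bond of the electron-poor iodoalkene; transmetallation to trivalent chromium gives alkenylchromium 13 with the alkene geometry retained, and this adds to the C3 aldehyde (Nozaki–Hiyama–Kishi reaction; the closest known type is the intramolecular nickel/chromium coupling of alkenyl iodides with aldehydes to cyclic allylic alcohols). The cyclohexene closes in a 6-exo-trig mode, since the C3=O bond that is attacked lies outside the new ring. The new C3 stereocentre is substrate-controlled: the trans-dioxolane holds O4 equatorial and antiperiplanar to the forming C2–C3 bond (polar Felkin–Anh alignment), and the half-chair with the carbonyl oxygen pseudoaxial and gauche to C5 should lead to the 3,4-cis alcohol of the shikimate series. The step needs chemoselectivity (the alkenylchromium attacks the aldehyde and spares the enoate and the acetal), retention of the iodoalkene geometry fixed in step 4 (only iodine cis to C6 can reach C3) and configurational integrity at C4 (the non-basic reagent does not enolise the aldehyde). High dilution suppresses intermolecular coupling.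

Step 9
Reactants: 14 methyl 4,5-O-isopropylideneshikimate
Product: 15 methyl 3-O-acetyl-4,5-O-isopropylideneshikimate
Conditions: Ac2O, pyridine, 4-(dimethylamino)pyridine (cat.), CH2Cl2, 0 °C
Reagents that add atoms: acetic anhydride, CC(=O)OC(C)=O
Why: Acylation of the allylic secondary alcohol with Ac2O under nucleophilic catalysis by 4-(dimethylamino)pyridine; no stereocentre is touched and the basic medium leaves the trans-acetal in place.

Step 10
Reactants: 15 methyl 3-O-acetyl-4,5-O-isopropylideneshikimate
Product: 16 methyl 3-O-acetylshikimate (4,5-diol)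
Conditions: 80% aq. AcOH, rt; toluene azeotrope; used at once
Reagents that add atoms: none
Why: Acid-catalysed acetal hydrolysis; the strained trans-fused dioxolane should open under conditions mild enough to keep the allylic acetate and the methyl ester, and the acidic medium slows acetyl migration from O3 to O4.

Step 11
Reactants: 16 methyl 3-O-acetylshikimate; 17 (R)-2-methylbutanoic acid
Product: 19 methyl 3-O-acetyl-4,5-bis-O-[(R)-2-methylbutanoyl]shikimate (target), via 5-O-monoester 18 (not isolated)
Conditions: 17 (3 equiv), N,N′-dicyclohexylcarbodiimide (3 equiv), 4-(dimethylamino)pyridine (0.3 equiv), CH2Cl2, 0 °C → rt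
Reagents that add atoms: (R)-2-methylbutanoic acid, CC[C@@H](C)C(=O)O
Why: Steglich esterification (carbodiimide activation, acyl transfer through the acylpyridinium) of both secondary hydroxyls; the ring stereocentres are not involved, and low temperature with substoichiometric 4-(dimethylamino)pyridine should keep the α-stereocentre of the acid from epimerising.

**Compound list**

1 | (4R,5R)-2,2-dimethyl-1,3-dioxolane-4,5-dimethanol (2,3-O-isopropylidene-D-threitol) | OC[C@H]1OC(C)(C)O[C@@H]1CO | starting material
2 | {(4R,5R)-5-[(4-methoxybenzyloxy)methyl]-2,2-dimethyl-1,3-dioxolan-4-yl}methanol | COc1ccc(COC[C@H]2OC(C)(C)O[C@@H]2CO)cc1 | intermediate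
3 | diethyl malonate | CCOC(=O)CC(=O)OCC | starting material
4 | {(4R,5R)-5-[(4-methoxybenzyloxy)methyl]-2,2-dimethyl-1,3-dioxolan-4-yl}methyl trifluoromethanesulfonate | COc1ccc(COC[C@H]2OC(C)(C)O[C@@H]2COS(=O)(=O)C(F)(F)F)cc1 | intermediate (not isolated)
5 | diethyl 2-({(4R,5R)-5-[(4-methoxybenzyloxy)methyl]-2,2-dimethyl-1,3-dioxolan-4-yl}methyl)malonate | COc1ccc(COC[C@H]2OC(C)(C)O[C@@H]2CC(C(=O)OCC)C(=O)OCC)cc1 | intermediate
6 | iodoform | IC(I)I | starting material
7 | diethyl 2-(diiodomethyl)-2-({(4R,5R)-5-[(4-methoxybenzyloxy)methyl]-2,2-dimethyl-1,3-dioxolan-4-yl}methyl)malonate | COc1ccc(COC[C@H]2OC(C)(C)O[C@@H]2CC(C(I)I)(C(=O)OCC)C(=O)OCC)cc1 | intermediate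
8 | dipotassium 2-(diiodomethyl)-2-({(4R,5R)-5-[(4-methoxybenzyloxy)methyl]-2,2-dimethyl-1,3-dioxolan-4-yl}methyl)malonate | COc1ccc(COC[C@H]2OC(C)(C)O[C@@H]2CC(C(I)I)(C(=O)[O-])C(=O)[O-])cc1.[K+].[K+] | intermediate (not isolated)
9 | (E)-3-iodo-2-({(4R,5R)-5-[(4-methoxybenzyloxy)methyl]-2,2-dimethyl-1,3-dioxolan-4-yl}methyl)prop-2-enoic acid | COc1ccc(COC[C@H]2OC(C)(C)O[C@@H]2C/C(C(=O)O)=C\I)cc1 | intermediate
10 | methyl (E)-3-iodo-2-({(4R,5R)-5-[(4-methoxybenzyloxy)methyl]-2,2-dimethyl-1,3-dioxolan-4-yl}methyl)prop-2-enoate | COc1ccc(COC[C@H]2OC(C)(C)O[C@@H]2C/C(C(=O)OC)=C\I)cc1 | intermediate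
11 | methyl (E)-2-{[(4R,5R)-5-(hydroxymethyl)-2,2-dimethyl-1,3-dioxolan-4-yl]methyl}-3-iodoprop-2-enoate | OC[C@H]1OC(C)(C)O[C@@H]1C/C(C(=O)OC)=C\I | intermediate
12 | methyl (E)-2-{[(4R,5S)-5-formyl-2,2-dimethyl-1,3-dioxolan-4-yl]methyl}-3-iodoprop-2-enoate | O=C[C@H]1OC(C)(C)O[C@@H]1C/C(C(=O)OC)=C\I | intermediate
13 | alkenylchromium dichloride formed from 12 (chromium in place of iodine at C2, cis to C6) | O=C[C@H]1OC(C)(C)O[C@@H]1C/C(C(=O)OC)=C\[Cr](Cl)Cl | intermediate (not isolated)
14 | methyl 4,5-O-isopropylideneshikimate (trans-fused acetonide, natural shikimate configuration at C3, C4 and C5) | COC(=O)C1=C[C@@H](O)[C@H]2OC(C)(C)O[C@@H]2C1 | intermediate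
15 | methyl 3-O-acetyl-4,5-O-isopropylideneshikimate | COC(=O)C1=C[C@@H](OC(C)=O)[C@H]2OC(C)(C)O[C@@H]2C1 | intermediate
16 | methyl 3-O-acetylshikimate | COC(=O)C1=C[C@@H](OC(C)=O)[C@@H](O)[C@H](O)C1 | intermediate
17 | (R)-2-methylbutanoic acid | CC[C@@H](C)C(=O)O | starting material
18 | methyl 3-O-acetyl-5-O-[(R)-2-methylbutanoyl]shikimate | COC(=O)C1=C[C@@H](OC(C)=O)[C@@H](O)[C@H](OC(=O)[C@H](C)CC)C1 | intermediate (not isolated)
19 | methyl 3-O-acetyl-4,5-bis-O-[(R)-2-methylbutanoyl]shikimate | CC[C@@H](C)C(=O)O[C@@H]1[C@H](OC(C)=O)C=C(C(=O)OC)C[C@H]1OC(=O)[C@H](C)CC | target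

**Step count**

Total: 11 steps. Longest linear sequence: 11 steps (1 → 19); compounds 3, 6 and 17 are bought and enter directly.

**Steps most likely to fail**

Step 8. Facial selectivity in the addition to the aldehyde may be poor, or may favour the pseudoequatorial carbinol, because the tether and not the Felkin–Anh preference may decide the orientation of the carbonyl group in the cyclic transition state. The fallback sets out from 12 and comes back at 15. The ring closure is run as in step 8, and the C3 epimer, methyl 4,5-O-isopropylidene-3-epi-shikimate F1, is separated from any 14. F1 is then treated with acetic acid, PPh3 and diisopropyl azodicarboxylate in THF at 0 °C (Mitsunobu reaction). Displacement at the allylic carbon with inversion installs the O3 acetate in the shikimate configuration and gives 15 directly, while any 14 formed alongside is acetylated as in step 9, so both epimers converge.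

Step 3. The hindered, β-branched malonate enolate may capture the iodoform-derived carbene slowly, so that iodoform is consumed unproductively and 5 is recovered. The fallback sets out from 2 and comes back at 10, replacing steps 2–5. Triflate 4 is made from 2 as in step 2 and is alkylated with the sodium salt of methyl 1,3-dithiane-2-carboxylate (NaH, DMF, 0 °C) to give methyl 2-({(4R,5R)-5-[(4-methoxybenzyloxy)methyl]-2,2-dimethyl-1,3-dioxolan-4-yl}methyl)-1,3-dithiane-2-carboxylate F2. Oxidative hydrolysis of the dithiane (N-bromosuccinimide, aqueous acetone, 0 °C) would give the α-keto ester methyl 3-{(4R,5R)-5-[(4-methoxybenzyloxy)methyl]-2,2-dimethyl-1,3-dioxolan-4-yl}-2-oxopropanoate F3. Wittig iodomethylenation of the activated ketone with Ph3P=CHI (from (iodomethyl)triphenylphosphonium iodide and NaN(SiMe3)2, THF, −78 °C → rt) should then give the iodoalkene as geometric isomers, from which the E isomer 10 is separated by chromatography.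

Step 10. Once the 4-hydroxyl is free, the acetyl group may migrate from O3 to the cis-disposed O4 during hydrolysis, handling or the base-catalysed acylation of step 11, which would scramble the ester pattern. The fallback sets out from 14 and comes back at 19, reversing the order in which the acyl groups are introduced.
- Alcohol 14 is silylated (TBSOTf, 2,6-lutidine, CH2Cl2, −78 °C) to methyl 3-O-(tert-butyldimethylsilyl)-4,5-O-isopropylideneshikimate F4.
- The strained acetal is hydrolysed (80% aq. AcOH, rt) to methyl 3-O-(tert-butyldimethylsilyl)shikimate F5.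
- Steglich esterification with 17 (N,N′-dicyclohexylcarbodiimide, 4-(dimethylamino)pyridine, CH2Cl2) gives methyl 3-O-(tert-butyldimethylsilyl)-4,5-bis-O-[(R)-2-methylbutanoyl]shikimate F6.
- Acidic desilylation (HF·pyridine, THF, 0 °C → rt) gives methyl 4,5-bis-O-[(R)-2-methylbutanoyl]shikimate F7; the α-branched esters should migrate far less readily than an acetate.
- Acetylation of O3 (Ac2O, pyridine, 4-(dimethylamino)pyridine, 0 °C) then gives 19.

**Further compounds**

F1 | step 8 | methyl 4,5-O-isopropylidene-3-epi-shikimate | COC(=O)C1=C[C@H](O)[C@H]2OC(C)(C)O[C@@H]2C1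
F2 | step 3 | methyl 2-({(4R,5R)-5-[(4-methoxybenzyloxy)methyl]-2,2-dimethyl-1,3-dioxolan-4-yl}methyl)-1,3-dithiane-2-carboxylate | COc1ccc(COC[C@H]2OC(C)(C)O[C@@H]2CC3(C(=O)OC)SCCCS3)cc1
F3 | step 3 | methyl 3-{(4R,5R)-5-[(4-methoxybenzyloxy)methyl]-2,2-dimethyl-1,3-dioxolan-4-yl}-2-oxopropanoate | COc1ccc(COC[C@H]2OC(C)(C)O[C@@H]2CC(=O)C(=O)OC)cc1
F4 | step 10 | methyl 3-O-(tert-butyldimethylsilyl)-4,5-O-isopropylideneshikimate | COC(=O)C1=C[C@@H](O[Si](C)(C)C(C)(C)C)[C@H]2OC(C)(C)O[C@@H]2C1
F5 | step 10 | methyl 3-O-(tert-butyldimethylsilyl)shikimate | COC(=O)C1=C[C@@H](O[Si](C)(C)C(C)(C)C)[C@@H](O)[C@H](O)C1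
F6 | step 10 | methyl 3-O-(tert-butyldimethylsilyl)-4,5-bis-O-[(R)-2-methylbutanoyl]shikimate | COC(=O)C1=C[C@@H](O[Si](C)(C)C(C)(C)C)[C@@H](OC(=O)[C@H](C)CC)[C@H](OC(=O)[C@H](C)CC)C1
F7 | step 10 | methyl 4,5-bis-O-[(R)-2-methylbutanoyl]shikimate | COC(=O)C1=C[C@@H](O)[C@@H](OC(=O)[C@H](C)CC)[C@H](OC(=O)[C@H](C)CC)C1
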